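**Retrosynthetic overview**
1. The target is (13S)-6β-hydroxy-9α,13-epoxylabdane-19,20:16,15-diolide. All twenty carbons, the C19 carboxyl, the 6β- and 9α-oxygens and the stereocentres C4, C5, C6, C8, C9 and C10 are taken from (+)-marrubiin (1).
2. Last bond: C20–O of the δ-lactone ⇒ 6β-hydroxy-19-oic acid. A light-generated 6β-alkoxy radical takes H from the 1,3-diaxial C20 methyl and copper closes the C–O bond (19,6β-lactone transposed to 19,20-lactone).
3. Spiro γ-lactone ⇒ lactol methyl ether ⇒ spiro enol ether. The C13–O9 bond comes from the furan and the 9α-OH by anodic dimethoxylation and acid spiroetherification (C13 is set here).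
4. Ring order (forward): spiro tetrahydrofuran with its oxygenated five-membered ring → spiro γ-lactone → opening of the old 19,6β-lactone → 19,20 δ-lactone.

Assumption: (+)-marrubiin, the bulk bitter diterpene of white horehound, is taken as a purchasable, inexpensive chiral-pool compound.
Numbering: labdane numbering (C19 = carboxyl carbon on C4, C20 = carbon on C10, C17 = methyl on C8, C16 = the furan/lactone carbon bonded to C13, C14–C15 = the other two).

**Step 1**
Reactants: 1 (+)-marrubiin
Product: 3 (13S)-9α,13:15,16-diepoxy-16-methoxylabd-14-en-19,6β-olide (C16 anomers), via dimethoxydihydrofuran 2 (not isolated)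
Conditions: graphite anode, Pt cathode, undivided cell, Et4NOTs, MeOH, 2.2 F/mol, −10 °C; then solvent switch to toluene, PPTS (10 mol%), 40 °C, N2 stream to remove MeOH; SiO2 chromatography
Reagents that add atoms: methanol (SMILES: CO)
Why: Clauson-Kaas-type anodic 2,5-dimethoxylation touches only the furan, and PPTS then ionises the C15 acetal of 2 to an allyl oxocarbenium whose tertiary end C13 is captured 5-exo by the axial 9α-OH (SN1′ spiroetherification, the reverse of the acid opening of premarrubiin-type ethers); C13 is set in this reversible closure from the fixed 9α-oxygen, and because both C13 epimers form and interconvert under the acid, the 13S epimer (C16 syn to C10) is collected and the 13R epimer is resubmitted to PPTS, while the C16 acetal centre disappears in step 3.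

**Step 2**
Reactants: 3 (13S)-9α,13:15,16-diepoxy-16-methoxylabd-14-en-19,6β-olide
Product: 4 (13S)-9α,13:15,16-diepoxy-16-methoxylabdan-19,6β-olide
Conditions: H2 (1 atm), 5% Rh/Al2O3, EtOAc, Et3N (1%), 23 °C
Reagents that add atoms: none
Why: Catalytic hydrogenation of the electron-rich enol ether C14=C15; rhodium on alumina with a trace of amine avoids hydrogenolysis of the allylic C13–O9 bond and acid-induced acetal scrambling, and no stereocentre is formed or touched.

**Step 3**
Reactants: 4 (13S)-9α,13:15,16-diepoxy-16-methoxylabdan-19,6β-olide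
Product: 5 (13S)-9α,13-epoxylabdane-19,6β:16,15-diolide
Conditions: CrO3, H2SO4, H2O, acetone, 0 → 23 °C
Reagents that add atoms: water (SMILES: O)
Why: Jones oxidation: aqueous acid hydrolyses the methyl lactol ether to the lactol and hexavalent chromium oxidises it to the γ-lactone; the molecule has no other oxidisable group and the quaternary C13 cannot epimerise.

**Step 4**
Reactants: 5 (13S)-9α,13-epoxylabdane-19,6β:16,15-diolide
Product: 7 (13S)-9α,13-epoxy-6β-hydroxylabdan-16,15-olid-19-oic acid, via dipotassium dicarboxylate 6 (not isolated)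
Conditions: KOH (10 equiv), EtOH/H2O 4:1, 80 °C; then 1 M HCl to pH 2, 0 → 23 °C, 2 h
Reagents that add atoms: potassium hydroxide (SMILES: [K+].[OH-])
Why: Saponification opens both lactones by acyl–oxygen cleavage, so no stereocentre is touched, and on acidification only the primary 15-OH recloses onto the α-alkoxy, α-quaternary C16 acid (Thorpe–Ingold-accelerated γ-lactonisation), whereas the hindered 6β-hydroxy-19-oic acid pair (the marrubiinic acid arrangement) stays open in cold dilute acid.

**Step 5**
Reactants: 7 (13S)-9α,13-epoxy-6β-hydroxylabdan-16,15-olid-19-oic acid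
Product: 9 (13S)-9α,13-epoxy-6β-hydroxylabdane-19,20:16,15-diolide (target), via 6β-nitrite 8 (not isolated)
Conditions: t-BuONO (10 equiv), CH2Cl2, 23 °C, dark, then evaporate; Cu(OAc)2 (1.5 equiv), pyridine (3 equiv), MeCN, hν (365 nm), 10 °C, Ar sparge
Reagents that add atoms: none
Why: Proposed new method: copper-interrupted nitrite photolysis (alcohol-directed δ-C–H lactonisation) — 365 nm light cleaves the O–NO bond of 8, the 6β-alkoxy radical abstracts hydrogen from the 1,3-diaxial C20 methyl through a six-membered transition state (O···C about 2.5 Å; C19 has no hydrogen and the equatorial C18 is out of reach), and the neopentyl C20 radical, which has no β-hydrogen to lose, is captured by the divalent copper held on the equally 1,3-diaxial C19 carboxylate to give a trivalent alkylcopper carboxylate that reductively eliminates the C20–O bond without a free cation (no Wagner–Meerwein shift), leaving the 6β-OH free and monovalent copper; no stereocentre is formed; the closest known reactions are the Barton nitrite photolysis with radical exchange (iodine or BrCCl3 traps) and the Kochi/Kharasch–Sosnovsky oxidative acyloxylation of alkyl radicals by Cu(OAc)2.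

**Compound list**
1 | (+)-marrubiin, 9α-hydroxy-15,16-epoxylabda-13(16),14-dien-19,6β-olide (5α-H, 8α-Me, 10β-Me) | C[C@@H]1C[C@@H]2[C@@H]3[C@](C)(CCC[C@]3(C)C(=O)O2)[C@@]1(O)CCc1ccoc1 | starting material
2 | 9α-hydroxy-15,16-dimethoxy-15,16-epoxylabd-13-en-19,6β-olide (acetal diastereomers) | C[C@@H]1C[C@@H]2[C@@H]3[C@](C)(CCC[C@]3(C)C(=O)O2)[C@@]1(O)CCC1=CC(OC)OC1OC | intermediate
3 | (13S)-9α,13:15,16-diepoxy-16-methoxylabd-14-en-19,6β-olide (C16 anomers) | C[C@@H]1C[C@@H]2[C@@H]3[C@](C)(CCC[C@]3(C)C(=O)O2)[C@@]12CC[C@@]3(C=COC3OC)O2 | intermediate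
4 | (13S)-9α,13:15,16-diepoxy-16-methoxylabdan-19,6β-olide (C16 anomers) | C[C@@H]1C[C@@H]2[C@@H]3[C@](C)(CCC[C@]3(C)C(=O)O2)[C@@]12CC[C@@]3(CCOC3OC)O2 | intermediate
5 | (13S)-9α,13-epoxylabdane-19,6β:16,15-diolide | C[C@@H]1C[C@@H]2[C@@H]3[C@](C)(CCC[C@]3(C)C(=O)O2)[C@@]12CC[C@@]3(CCOC3=O)O2 | intermediate
6 | dipotassium (13S)-9α,13-epoxy-6β,15-dihydroxylabdane-16,19-dioate | C[C@@H]1C[C@@H](O)[C@@H]2[C@](C)(CCC[C@]2(C)C(=O)[O-])[C@@]12CC[C@](CCO)(C(=O)[O-])O2.[K+].[K+] | intermediate
7 | (13S)-9α,13-epoxy-6β-hydroxylabdan-16,15-olid-19-oic acid | C[C@@H]1C[C@@H](O)[C@@H]2[C@](C)(CCC[C@]2(C)C(=O)O)[C@@]12CC[C@@]3(CCOC3=O)O2 | intermediate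
8 | 6β-nitrite ester of 7 | C[C@@H]1C[C@@H](ON=O)[C@@H]2[C@](C)(CCC[C@]2(C)C(=O)O)[C@@]12CC[C@@]3(CCOC3=O)O2 | intermediate
9 | (13S)-9α,13-epoxy-6β-hydroxylabdane-19,20:16,15-diolide (CNP0393616.1) | C[C@@H]1C[C@@H](O)[C@@H]2[C@]3(CCC[C@]2(C)C(=O)OC3)[C@@]12CC[C@@]1(CCOC1=O)O2 | target

**Totals**
Total step count: 5. Longest linear sequence: 5 steps (1 → 3 → 4 → 5 → 7 → 9).

**Three steps most likely to fail**

Step 1 (spiroetherification and C13). The 9α-OH may instead close on C16 to give a six-membered 9,16-acetal, or the cation may lose H16 to give a 16-methoxyfuran. C1H2 and the C17 methyl make the α-face around C9 almost mirror-symmetric, so the C13 ratio is expected to be near 1:1 and the step relies on separation and acid recycling. The fallback sets out from 1 and comes back to the route at 5; it forms the spiro centre by a reversible oxa-Michael addition at the lactone oxidation level, where C13 already carries the substituents of the target. Sensitised photooxygenation of 1 (O2, tetraphenylporphyrin, hν, CH2Cl2/MeOH, −78 °C) gives, after methanol opens the endoperoxide at C15, the 15-methoxy-16-hydroperoxide F1. Ac2O/pyridine dehydrates it to the 15-methoxybutenolide F2, with the carbonyl at C16. HCl in aqueous THF hydrolyses the pseudo-ester to the 15-hydroxybutenolide F3. In K2CO3/aqueous MeOH its ring-opened formyl acrylate takes up the 9α-OH at C13 (β to the aldehyde) reversibly, giving the spiro 15-hydroxy lactone F4 under thermodynamic control. NaBH4 and then HCl reduce the masked aldehyde and close the γ-lactone, which is 5.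

Step 4 (telling the two hydroxy acids apart). If the 6β-hydroxy-19-acid also relactonises, or the 15-hydroxy-16-acid does not, 7 is not obtained cleanly. The fallback sets out from 4 and comes back to the route at 9; it keeps the spiro ring as the base-stable methyl acetal so that only one lactone can open. KOH (aqueous EtOH, 80 °C) followed by acidification to pH 4 at 0 °C gives the hydroxy acid acetal F5. t-BuONO converts it into the nitrite F6, and the copper-mediated photolysis of step 5 gives the 19,20-olide acetal F7. mCPBA with BF3·OEt2 then oxidises the methyl lactol ether to the γ-lactone in the presence of the free 6β-OH, which is 9.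

Step 5 (the proposed copper-interrupted nitrite photolysis). The C20 radical may recombine with NO to give the C20 oxime, the copper may close the 6β,20-ether instead of the lactone, or the copper carboxylate may photodecarboxylate. The fallback uses known chemistry, sets out from 8 and comes back to the route at 9. Photolysis of 8 (365 nm, benzene) in the presence of iodine traps the C20 radical by radical exchange as the 20-iodo hydroxy acid F8. K2CO3 in DMF at 60 °C then closes the δ-lactone by intramolecular displacement of iodide by the C19 carboxylate (the neutral 6β-OH does not compete), which is 9.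

**Further compounds**
F1 | step 1 | 9α-hydroxy-16-hydroperoxy-15-methoxy-15,16-epoxylabd-13-en-19,6β-olide (acetal diastereomers) | C[C@@H]1C[C@@H]2[C@@H]3[C@](C)(CCC[C@]3(C)C(=O)O2)[C@@]1(O)CCC1=CC(OC)OC1OO
F2 | step 1 | 9α-hydroxy-15-methoxylabd-13-ene-19,6β:16,15-diolide | C[C@@H]1C[C@@H]2[C@@H]3[C@](C)(CCC[C@]3(C)C(=O)O2)[C@@]1(O)CCC1=CC(OC)OC1=O
F3 | step 1 | 9α,15-dihydroxylabd-13-ene-19,6β:16,15-diolide | C[C@@H]1C[C@@H]2[C@@H]3[C@](C)(CCC[C@]3(C)C(=O)O2)[C@@]1(O)CCC1=CC(O)OC1=O
F4 | step 1 | (13S)-9α,13-epoxy-15-hydroxylabdane-19,6β:16,15-diolide | C[C@@H]1C[C@@H]2[C@@H]3[C@](C)(CCC[C@]3(C)C(=O)O2)[C@@]12CC[C@@]3(CC(O)OC3=O)O2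
F5 | step 4 | (13S)-9α,13:15,16-diepoxy-6β-hydroxy-16-methoxylabdan-19-oic acid | C[C@@H]1C[C@@H](O)[C@@H]2[C@](C)(CCC[C@]2(C)C(=O)O)[C@@]12CC[C@@]3(CCOC3OC)O2
F6 | step 4 | 6β-nitrite ester of F5 | C[C@@H]1C[C@@H](ON=O)[C@@H]2[C@](C)(CCC[C@]2(C)C(=O)O)[C@@]12CC[C@@]3(CCOC3OC)O2
F7 | step 4 | (13S)-9α,13:15,16-diepoxy-6β-hydroxy-16-methoxylabdan-19,20-olide | C[C@@H]1C[C@@H](O)[C@@H]2[C@]3(CCC[C@]2(C)C(=O)OC3)[C@@]12CC[C@@]1(CCOC1OC)O2
F8 | step 5 | (13S)-9α,13-epoxy-6β-hydroxy-20-iodolabdan-16,15-olid-19-oic acid | C[C@@H]1C[C@@H](O)[C@@H]2[C@](CI)(CCC[C@]2(C)C(=O)O)[C@@]12CC[C@@]3(CCOC3=O)O2
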